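**Strategy.** The route rests on disconnecting the C4–C5 bond of the cyclohexane ring (numbered as in the name of 20: C1 bears the propanal chain, C2 the aryloxymethyl group, C6 the isopropylidene). C5 is the allylic methylene of the exocyclic C6=C(CH3)2 alkene, so a primary C4 radical is added 6-endo to the CH2 terminus of a 2,3-disubstituted buta-1,3-diene; hydrogen transfer to the far end of the allyl radical then gives ring and tetrasubstituted alkene in one operation. The precursor is an acyclic selenide that already carries the C1–C2–C3 stereotriad, set by a Claisen rearrangement on the ring-locked ketene acetal of (R)-β-methyl-γ-butyrolactone; this temporary lactone is then opened by phenylselenide at the future C4.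

Key step: step 8

Remark: 8, 18, 2 (as a THF solution) and 5 are taken as commercial; 9 is carried as its C3 epimer mixture because C3 becomes trigonal again in step 5.

Step 1
Reactants: 1 prop-2-yn-1-ol; 2 isopropenylmagnesium bromide
Product: 4 (2Z)-3-iodo-2-(prop-1-en-2-yl)prop-2-en-1-ol, via alkenylmagnesium alkoxide 3 (not isolated)
Conditions: 2 (2.5 equiv), CuI (10 mol %), THF, −10 °C → rt; then I2, −40 → 0 °C; aqueous work-up
Reagents that add atoms: iodine, II
Why: Copper-catalysed carbomagnesiation of a propargylic alcohol, in which the magnesium alkoxide directs anti addition (alkenyl group to C2, magnesium to C3 in a five-membered chelate) and iodinolysis with retention fixes the Z geometry with iodine cis to CH2OH.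

Step 2
Reactants: 4 (2Z)-3-iodo-2-(prop-1-en-2-yl)prop-2-en-1-ol; 5 2-vinyl-1,3-dioxolane
Product: 7 (2Z)-5-(1,3-dioxolan-2-yl)-2-(prop-1-en-2-yl)pent-2-en-1-ol, via B-alkyl-9-BBN 6 (not isolated)
Conditions: 5, 9-BBN (0.5 M in THF), 0 °C → rt; then 4, PdCl2(dppf) (5 mol %), 3 M aq NaOH, THF, 50 °C
Reagents that add atoms: none
Why: B-alkyl Suzuki–Miyaura coupling, in which anti-Markovnikov hydroboration of 5 gives the primary alkylborane that couples with the alkenyl iodide with retention of the Z geometry and in the presence of the free hydroxyl.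

Step 3
Reactants: 8 (4R)-4-methyloxolan-2-one
Product: 9 (3R,4R)-3,4-dimethyloxolan-2-one (trans isomer expected to predominate)
Conditions: LiN(iPr)2, THF, −78 °C; MeI, −78 → −30 °C
Reagents that add atoms: iodomethane, CI
Why: Lactone enolate alkylation, in which iodomethane should enter trans to the C4 methyl group, although the C3 configuration is of no consequence for the route.

Step 4
Reactants: 9 (3R,4R)-3,4-dimethyloxolan-2-one
Product: 11 (3R,4R)-2,2-diethoxy-3,4-dimethyloxolane, via O-ethyl lactonium tetrafluoroborate 10 (not isolated)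
Conditions: Et3O+ BF4−, CH2Cl2, rt; then NaOEt, EtOH, −78 → 0 °C
Reagents that add atoms: triethyloxonium tetrafluoroborate, CC[O+](CC)CC.F[B-](F)(F)F; sodium ethoxide, CC[O-].[Na+]
Why: O-Alkylation of the lactone carbonyl gives the dialkoxycarbenium salt, which ethoxide captures at carbon (ortho ester synthesis).

Step 5
Reactants: 11 (3R,4R)-2,2-diethoxy-3,4-dimethyloxolane; 7 (2Z)-5-(1,3-dioxolan-2-yl)-2-(prop-1-en-2-yl)pent-2-en-1-ol
Product: 14 (3R,4R)-3-[(4S)-6-(1,3-dioxolan-2-yl)-2-methyl-3-methylidenehex-1-en-4-yl]-3,4-dimethyloxolan-2-one, via mixed ortho-lactone 12 (not isolated), via cyclic ketene acetal 13 (not isolated)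
Conditions: 11 (3 equiv), tBuCO2H (10 mol %), xylene, 140 °C, EtOH distilled off
Reagents that add atoms: none
Why: Johnson–Claisen (ortho ester Claisen) rearrangement, in which acid-catalysed exchange and loss of ethanol give the ring-locked ketene acetal (C3 methyl cis to the allyloxy oxygen) whose [3,3] shift through a chair, on the face anti to the C4 methyl and with the Z-alkene chain pseudo-axial, should set the quaternary C3 and the adjacent side-chain stereocenter together and deliver the 2,3-disubstituted diene.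

Step 6
Reactants: 14 (3R,4R)-3-[(4S)-6-(1,3-dioxolan-2-yl)-2-methyl-3-methylidenehex-1-en-4-yl]-3,4-dimethyloxolan-2-one
Product: 15 (2R,3R)-2-[(4S)-6-(1,3-dioxolan-2-yl)-2-methyl-3-methylidenehex-1-en-4-yl]-2,3-dimethyl-4-(phenylselanyl)butanoic acid
Conditions: PhSeSePh, Na, THF, 65 °C; then 14, DMF, 110 °C; aq NH4Cl
Reagents that add atoms: diphenyl diselenide, c1ccccc1[Se][Se]c1ccccc1
Why: SN2 opening of the lactone at the O–CH2 carbon by the soft benzeneselenolate anion (alkyl–oxygen cleavage) cuts the temporary ring and installs the radical precursor without touching a stereocenter, the quaternary α-carbon shielding the carbonyl from acyl attack.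

Step 7
Reactants: 15 (2R,3R)-2-[(4S)-6-(1,3-dioxolan-2-yl)-2-methyl-3-methylidenehex-1-en-4-yl]-2,3-dimethyl-4-(phenylselanyl)butanoic acid
Product: 16 (2R,3R)-2-[(4S)-6-(1,3-dioxolan-2-yl)-2-methyl-3-methylidenehex-1-en-4-yl]-2,3-dimethyl-4-(phenylselanyl)butan-1-ol
Conditions: LiAlH4, THF, 0 → 65 °C; H2O, aq NaOH
Reagents that add atoms: none
Why: Hydride reduction of the carboxylic acid to the neopentyl alcohol, to which selenide, diene and acetal are inert.

Step 8
Reactants: 16 (2R,3R)-2-[(4S)-6-(1,3-dioxolan-2-yl)-2-methyl-3-methylidenehex-1-en-4-yl]-2,3-dimethyl-4-(phenylselanyl)butan-1-ol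
Product: 17 {(1S,2S,6S)-2-[2-(1,3-dioxolan-2-yl)ethyl]-1,6-dimethyl-3-(propan-2-ylidene)cyclohexyl}methanol
Conditions: Bu3SnH (1.3 equiv, syringe pump, 6 h), AIBN (20 mol %), PhH, 80 °C, 0.005 M
Reagents that add atoms: none
Why: Bu3Sn• abstracts the phenylselanyl group to give the primary C4 radical, which adds to the unsubstituted CH2 terminus (future C5) of the diene; the resulting allyl radical then takes hydrogen from Bu3SnH at its primary terminus, leaving the double bond as the exocyclic C6=C(CH3)2. The closest known reaction type is the tin hydride-mediated cyclization of alkyl selenides or halides onto 1,3-dienes, with the endo preference of 5-substituted hex-5-enyl radicals. The cyclohexane ring closes in the 6-endo-trig mode. No stereocenter is formed, and C1, C2 and C3 are carried through unchanged. The step needs three regioselectivities: 6-endo over 5-exo should hold because 5-exo attack would hit the fully substituted diene carbon and give an unstabilised primary radical, 6-endo over 7-endo rests on the usual ring-size preference, and hydrogen delivery to the primary rather than the tertiary, ring-bound allyl terminus rests on sterics and on forming the more substituted alkene. High dilution and slow stannane addition are used to keep reduction of the uncyclised radical low.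

Step 9
Reactants: 17 {(1S,2S,6S)-2-[2-(1,3-dioxolan-2-yl)ethyl]-1,6-dimethyl-3-(propan-2-ylidene)cyclohexyl}methanol; 18 7-hydroxy-6,8-dimethoxy-2H-chromen-2-one (isofraxidin)
Product: 19 7-({(1S,2S,6S)-2-[2-(1,3-dioxolan-2-yl)ethyl]-1,6-dimethyl-3-(propan-2-ylidene)cyclohexyl}methoxy)-6,8-dimethoxy-2H-chromen-2-one
Conditions: PPh3, DIAD, THF (1 M), sonication, 25–40 °C
Reagents that add atoms: none
Why: Mitsunobu etherification of the primary neopentyl alcohol with the acidic phenol (a vinylogous carboxylic acid), run at high concentration with sonication because displacement at a neopentyl carbon is slow; no stereocenter is involved.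

Step 10
Reactants: 19 7-({(1S,2S,6S)-2-[2-(1,3-dioxolan-2-yl)ethyl]-1,6-dimethyl-3-(propan-2-ylidene)cyclohexyl}methoxy)-6,8-dimethoxy-2H-chromen-2-one
Product: 20 3-[(1S,2S,3S)-2-{[(6,8-dimethoxy-2-oxo-2H-chromen-7-yl)oxy]methyl}-2,3-dimethyl-6-(propan-2-ylidene)cyclohexyl]propanal
Conditions: PPTS (20 mol %), acetone/H2O (10:1), 55 °C
Reagents that add atoms: water, O
Why: Acetal hydrolysis under weak acid, chosen so that the liberated aldehyde should not undergo a Prins or carbonyl-ene closure onto the isopropylidene group.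

**Compound list**

1 | prop-2-yn-1-ol | C#CCO | starting material
2 | isopropenylmagnesium bromide | CC(=C)[Mg]Br | starting material
3 | bromomagnesium (2Z)-3-(bromomagnesio)-2-(prop-1-en-2-yl)prop-2-en-1-olate (chelated alkenylmagnesium alkoxide) | Br[Mg]OC/C(C(C)=C)=C\[Mg]Br | intermediate
4 | (2Z)-3-iodo-2-(prop-1-en-2-yl)prop-2-en-1-ol | OC/C(C(C)=C)=C\I | intermediate
5 | 2-vinyl-1,3-dioxolane | C=CC1OCCO1 | starting material
6 | 9-[2-(1,3-dioxolan-2-yl)ethyl]-9-borabicyclo[3.3.1]nonane | C1CC2CCCC(C1)B2CCC1OCCO1 | intermediate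
7 | (2Z)-5-(1,3-dioxolan-2-yl)-2-(prop-1-en-2-yl)pent-2-en-1-ol | OC/C(C(C)=C)=C\CCC1OCCO1 | intermediate
8 | (4R)-4-methyloxolan-2-one ((R)-β-methyl-γ-butyrolactone) | O=C1C[C@@H](C)CO1 | starting material
9 | (3R,4R)-3,4-dimethyloxolan-2-one | O=C1[C@H](C)[C@@H](C)CO1 | intermediate
10 | (3R,4R)-2-ethoxy-3,4-dimethyl-4,5-dihydro-3H-furan-1-ium tetrafluoroborate | CCOC=1[C@H](C)[C@@H](C)C[O+]=1.F[B-](F)(F)F | intermediate
11 | (3R,4R)-2,2-diethoxy-3,4-dimethyloxolane | CCOC1(OCC)[C@H](C)[C@@H](C)CO1 | intermediate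
12 | (4R)-2-ethoxy-2-{[(2Z)-5-(1,3-dioxolan-2-yl)-2-(prop-1-en-2-yl)pent-2-en-1-yl]oxy}-3,4-dimethyloxolane | CCOC1(OC/C(C(C)=C)=C\CCC2OCCO2)[C@H](C)[C@@H](C)CO1 | intermediate
13 | (3R)-5-{[(2Z)-5-(1,3-dioxolan-2-yl)-2-(prop-1-en-2-yl)pent-2-en-1-yl]oxy}-3,4-dimethyl-2,3-dihydrofuran | C=C(C)/C(COC1=C(C)[C@@H](C)CO1)=C/CCC2OCCO2 | intermediate
14 | (3R,4R)-3-[(4S)-6-(1,3-dioxolan-2-yl)-2-methyl-3-methylidenehex-1-en-4-yl]-3,4-dimethyloxolan-2-one | O=C1[C@](C)([C@@H](CCC2OCCO2)C(=C)C(C)=C)[C@@H](C)CO1 | intermediate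
15 | (2R,3R)-2-[(4S)-6-(1,3-dioxolan-2-yl)-2-methyl-3-methylidenehex-1-en-4-yl]-2,3-dimethyl-4-(phenylselanyl)butanoic acid | OC(=O)[C@](C)([C@@H](CCC1OCCO1)C(=C)C(C)=C)[C@@H](C)C[Se]c2ccccc2 | intermediate
16 | (2R,3R)-2-[(4S)-6-(1,3-dioxolan-2-yl)-2-methyl-3-methylidenehex-1-en-4-yl]-2,3-dimethyl-4-(phenylselanyl)butan-1-ol | OC[C@](C)([C@@H](CCC1OCCO1)C(=C)C(C)=C)[C@@H](C)C[Se]c2ccccc2 | intermediate
17 | {(1S,2S,6S)-2-[2-(1,3-dioxolan-2-yl)ethyl]-1,6-dimethyl-3-(propan-2-ylidene)cyclohexyl}methanol | OC[C@@]1(C)[C@@H](C)CCC(=C(C)C)[C@@H]1CCC2OCCO2 | intermediate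
18 | 7-hydroxy-6,8-dimethoxy-2H-chromen-2-one (isofraxidin) | COc1cc2ccc(=O)oc2c(OC)c1O | starting material
19 | 7-({(1S,2S,6S)-2-[2-(1,3-dioxolan-2-yl)ethyl]-1,6-dimethyl-3-(propan-2-ylidene)cyclohexyl}methoxy)-6,8-dimethoxy-2H-chromen-2-one | COc1cc2ccc(=O)oc2c(OC)c1OC[C@@]3(C)[C@@H](C)CCC(=C(C)C)[C@@H]3CCC4OCCO4 | intermediate
20 | 3-[(1S,2S,3S)-2-{[(6,8-dimethoxy-2-oxo-2H-chromen-7-yl)oxy]methyl}-2,3-dimethyl-6-(propan-2-ylidene)cyclohexyl]propanal | COc1cc2ccc(=O)oc2c(OC)c1OC[C@@]1(C)[C@@H](C)CCC(=C(C)C)[C@@H]1CCC=O | target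

**Count.** Total steps: 10. Longest linear sequence: 8 steps (8 to 20 through steps 3–10; the branch from 1 through steps 1, 2 and 5–10 is equally long).

**Steps most likely to fail**

Step 5. Exchange and elimination at the hindered ortho-lactone may be too slow, the diene may oligomerise at the temperature needed, or the chair preference may erode. The fallback replaces the thermal cyclic ketene acetal by an anionic Ireland–Claisen rearrangement; it sets out from 9 (with 7) and comes back at 14. Lactone 9 would be saponified (KOH, MeOH/H2O) and the hydroxy carboxylate silylated (tBuPh2SiCl, imidazole, DMF; then K2CO3, MeOH/H2O) to (3R)-4-[(tert-butyldiphenylsilyl)oxy]-2,3-dimethylbutanoic acid F1. Esterification with 7 (DCC, DMAP, CH2Cl2) would give the dienyl ester F2. Enolisation with LiN(iPr)2 in THF/DMPU at −78 °C and trapping with tBuMe2SiCl should give the silyl ketene acetal F3 with the C2 methyl cis to the allyloxy group. On warming, F3 should rearrange through a chair, on the face anti to the CH2OSi group as allylic strain dictates, to the acid F4 after aqueous work-up. Bu4NF in THF followed by brief stirring at pH 4 would remove the silyl ether and close the lactone to 14.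

Step 8. Hydrogen may be delivered to the ring-bound terminus of the allyl radical, closure may go 7-endo, or the radical may be reduced before it cyclises. The fallback closes the same C4–C5 bond by a two-electron alkylation; it sets out from 14 and comes back at 17. Lactone 14 would be opened with PhSNa (PhSH, NaH, DMF, 110 °C) to the sulfide acid F5, esterified (Me3SiCHN2, MeOH/PhMe) to the methyl ester F6 and oxidised at sulfur ((NH4)6Mo7O24, H2O2, EtOH, 0 °C) to the sulfone F7. Bromine (CH2Cl2, −78 °C) should add 1,4 across the diene to the bis-allylic dibromide F8; the symmetric reagent places a leaving group on the future C5 whichever end reacts first. LiN(iPr)2 (THF, −78 °C) would form the sulfone-stabilised carbanion at C4, which should close the ring by 6-exo-tet alkylation at C5 to the bromo sulfone ester F9. LiEt3BH (THF, 0 °C → rt) would reduce the ester to the alcohol and the remaining allylic bromide to methyl, giving the sulfone alcohol F10. Na/Hg (Na2HPO4, MeOH) would remove the sulfone to give 17.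

Step 9. Displacement at the neopentyl carbon may be outrun by decomposition of the oxyphosphonium intermediate and by alkylation of the hydrazide. The fallback separates activation from displacement; it sets out from 17 (with 18) and comes back at 19. Tf2O and 2,6-lutidine (CH2Cl2, −78 °C) would give the neopentyl triflate F11, which would be displaced by the caesium phenoxide of 18 (Cs2CO3, MeCN, 50 °C).

**Further compounds**

F1 | step 5 | (3R)-4-[(tert-butyldiphenylsilyl)oxy]-2,3-dimethylbutanoic acid (C2 epimer mixture) | OC(=O)C(C)[C@@H](C)CO[Si](c1ccccc1)(c1ccccc1)C(C)(C)C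
F2 | step 5 | (2Z)-5-(1,3-dioxolan-2-yl)-2-(prop-1-en-2-yl)pent-2-en-1-yl (3R)-4-[(tert-butyldiphenylsilyl)oxy]-2,3-dimethylbutanoate | C=C(C)/C(COC(=O)C(C)[C@@H](C)CO[Si](c1ccccc1)(c1ccccc1)C(C)(C)C)=C/CCC2OCCO2
F3 | step 5 | tert-butyldimethylsilyl ketene acetal of F2 (C2 methyl cis to the allyloxy group) | C=C(C)/C(CO/C(O[Si](C)(C)C(C)(C)C)=C(\C)[C@@H](C)CO[Si](c1ccccc1)(c1ccccc1)C(C)(C)C)=C/CCC2OCCO2
F4 | step 5 | (2R,3R)-4-[(tert-butyldiphenylsilyl)oxy]-2-[(4S)-6-(1,3-dioxolan-2-yl)-2-methyl-3-methylidenehex-1-en-4-yl]-2,3-dimethylbutanoic acid | OC(=O)[C@](C)([C@@H](CCC1OCCO1)C(=C)C(C)=C)[C@@H](C)CO[Si](c2ccccc2)(c2ccccc2)C(C)(C)C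
F5 | step 8 | (2R,3R)-2-[(4S)-6-(1,3-dioxolan-2-yl)-2-methyl-3-methylidenehex-1-en-4-yl]-2,3-dimethyl-4-(phenylsulfanyl)butanoic acid | OC(=O)[C@](C)([C@@H](CCC1OCCO1)C(=C)C(C)=C)[C@@H](C)CSc2ccccc2
F6 | step 8 | methyl (2R,3R)-2-[(4S)-6-(1,3-dioxolan-2-yl)-2-methyl-3-methylidenehex-1-en-4-yl]-2,3-dimethyl-4-(phenylsulfanyl)butanoate | COC(=O)[C@](C)([C@@H](CCC1OCCO1)C(=C)C(C)=C)[C@@H](C)CSc2ccccc2
F7 | step 8 | methyl (2R,3R)-4-(benzenesulfonyl)-2-[(4S)-6-(1,3-dioxolan-2-yl)-2-methyl-3-methylidenehex-1-en-4-yl]-2,3-dimethylbutanoate | COC(=O)[C@](C)([C@@H](CCC1OCCO1)C(=C)C(C)=C)[C@@H](C)CS(=O)(=O)c2ccccc2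
F8 | step 8 | bis-allylic 1,4-dibromide of F7 (C(CH2Br)=C(CH3)CH2Br unit, alkene isomer mixture) | COC(=O)[C@](C)([C@@H](CCC1OCCO1)C(CBr)=C(C)CBr)[C@@H](C)CS(=O)(=O)c2ccccc2
F9 | step 8 | methyl 3-(benzenesulfonyl)-5-(1-bromopropan-2-ylidene)-6-[2-(1,3-dioxolan-2-yl)ethyl]-1,2-dimethylcyclohexane-1-carboxylate (carried stereocentres as in 17, sulfonyl carbon as a mixture) | COC(=O)[C@@]1(C)[C@@H](C)C(S(=O)(=O)c2ccccc2)CC(=C(C)CBr)[C@@H]1CCC3OCCO3
F10 | step 8 | {3-(benzenesulfonyl)-6-[2-(1,3-dioxolan-2-yl)ethyl]-1,2-dimethyl-5-(propan-2-ylidene)cyclohexyl}methanol (carried stereocentres as in 17, sulfonyl carbon as a mixture) | OC[C@@]1(C)[C@@H](C)C(S(=O)(=O)c2ccccc2)CC(=C(C)C)[C@@H]1CCC3OCCO3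
F11 | step 9 | {(1S,2S,6S)-2-[2-(1,3-dioxolan-2-yl)ethyl]-1,6-dimethyl-3-(propan-2-ylidene)cyclohexyl}methyl trifluoromethanesulfonate | FC(F)(F)S(=O)(=O)OC[C@@]1(C)[C@@H](C)CCC(=C(C)C)[C@@H]1CCC2OCCO2
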